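The decalin is disconnected at C9–C10 and reconnected at C2–C7, which folds it into a bicyclo[2.2.2]octene: the all-cis triad C3(O)/C4(CH3)/C5(CH3) of ring A, flanked by C1=C2, becomes the endo-substituted ethano bridge and the methylated bridgehead, and C1=C10 the etheno bridge. An anionic oxy-Cope shift of the C7 vinyl carbinol then closes ring B, fixes the cis ring fusion at C10, moves the alkene to C1=C2 and unveils the C7 ketone in a single operation. The precursor, a tertiary vinyl carbinol with the vinyl group syn to the etheno bridge, comes from a masked o-benzoquinone Diels–Alder adduct; ring B is later oxidised to the C7/C8 diosphenol and O3 is esterified.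

Key step: step 7

Numbering: C1–C10 are the decalin atoms of the target (ring A = C1–C5 and C10, ring B = C5–C10). In the bicyclic intermediates the bicyclo locants 1, 2, 3, 4, 5, 6, 7, 8 correspond to target C2, C7, C6, C5, C10, C1, C3, C4.

Assumption: in the lipase resolution (step 3) the enantiomer needed is taken to be the slower-acylated one, as the empirical size rule for lipases suggests when the methyl-bearing C4 arm counts as the larger group; the sense has to be confirmed on the first run.

Step 1
Reactants: 1 2-methoxy-3-methylphenol; 2 (Z)-prop-1-enyl acetate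
Product: 4 racemic endo,endo adduct 7-acetoxy-3,3-dimethoxy-4,8-dimethylbicyclo[2.2.2]oct-5-en-2-one, via masked o-benzoquinone 3 (not isolated)
Conditions: PhI(OAc)2 (1.1 equiv), 2 (10 equiv), MeOH, slow addition of 1, 0 °C → 60 °C
Reagents that add atoms: methanol, CO
Why: Oxidative dearomatisation of the guaiacol by trivalent iodine in methanol gives the 6,6-dimethoxy-5-methylcyclohexa-2,4-dienone, which is trapped in an inverse-electron-demand Diels–Alder reaction in which the nucleophilic methyl-bearing carbon of the enol acetate bonds to the methylated diene terminus (C5) and the acetoxy carbon to the terminus next to the carbonyl (C2), while the endo rule together with the Z geometry places OAc (C3) and CH3 (C4) both syn to the new C1=C10 bridge, so that the relative configuration of C3, C4 and C5 is set (racemic).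

Step 2
Reactants: 4 racemic acetate
Product: 5 racemic 7-hydroxy-3,3-dimethoxy-4,8-dimethylbicyclo[2.2.2]oct-5-en-2-one
Conditions: HCl (cat.), MeOH, rt → 40 °C
Reagents that add atoms: none
Why: Acid-catalysed transesterification removes the acetate without ever forming the C3 alkoxide, so the β-hydroxy ketone is not exposed to retro-aldol opening of the C2–C3 bond, and the α-keto dimethyl ketal only exchanges degenerately with the solvent.

Step 3
Reactants: 5 racemic alcohol
Product: 6 (1R,4S,7R,8R)-7-hydroxy-3,3-dimethoxy-4,8-dimethylbicyclo[2.2.2]oct-5-en-2-one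
Conditions: Burkholderia cepacia lipase (immobilised), vinyl acetate, MTBE, 35 °C, run to just past half conversion
Reagents that add atoms: none
Why: Lipase-catalysed kinetic resolution by irreversible transesterification should acetylate one enantiomer of the secondary alcohol much faster, so that going slightly past half conversion leaves the slower enantiomer 6 in high enantiomeric purity and separable from the acetate by chromatography; no stereocentre is formed, but the absolute configuration of C3, C4 and C5 is selected here.

Step 4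
Reactants: 6 resolved alcohol
Product: 7 (1R,4S,7R,8R)-7-(tert-butyldimethylsilyloxy)-3,3-dimethoxy-4,8-dimethylbicyclo[2.2.2]oct-5-en-2-one
Conditions: TBSOTf, 2,6-lutidine, CH2Cl2, −78 → 0 °C
Reagents that add atoms: tert-butyldimethylsilyl trifluoromethanesulfonate, CC(C)(C)[Si](C)(C)OS(=O)(=O)C(F)(F)F
Why: Silylation of the hindered endo alcohol with the silyl triflate is fast, and because the ketone has no enolisable α-hydrogen (bridgehead C2 and ketal carbon C6) no silyl enol ether can form.

Step 5
Reactants: 7 silyl ether
Product: 8 (1R,4S,7R,8R)-7-(tert-butyldimethylsilyloxy)-4,8-dimethylbicyclo[2.2.2]oct-5-en-2-one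
Conditions: SmI2 (6 equiv), THF/MeOH, 0 °C → rt
Reagents that add atoms: none
Why: Single-electron reduction of the ketone by samarium diiodide expels each α-methoxy group in turn through the samarium enolate (reductive α-deoxygenation of an α-alkoxy ketone), and the β-silyloxy group cannot be eliminated because the intervening carbon C2 is a bridgehead.

Step 6
Reactants: 8 ketone; 9 vinylmagnesium bromide
Product: 10 (1R,2S,4S,7R,8R)-7-(tert-butyldimethylsilyloxy)-4,8-dimethyl-2-vinylbicyclo[2.2.2]oct-5-en-2-ol
Conditions: THF, −78 → 0 °C; then H2O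
Reagents that add atoms: none
Why: Grignard 1,2-addition to the C7 ketone should occur from the face flanked by the etheno bridge, whose sp2 C1–H points away, and not from the face shielded by the exo hydrogens of the C3–C4 bridge, which sets the new C7 stereocentre with the vinyl group syn to C1=C10 as the rearrangement requires.

Step 7
Reactants: 10 vinyl carbinol
Product: 13 cis-fused (3S,4R,5S,10S)-3-(tert-butyldimethylsilyloxy)-4,5-dimethyldecal-1-en-7-one, via potassium alkoxide 11 (not isolated), via potassium enolate 12 (not isolated)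
Conditions: KH, 18-crown-6, THF, 0 °C → rt; then AcOH, −78 °C
Reagents that add atoms: none
Why: KH deprotonates the tertiary alcohol and the crown-ether-separated alkoxide undergoes a charge-accelerated [3,3]-sigmatropic shift (anionic oxy-Cope rearrangement) of the 1,5-diene C9=C8–C7(O−)–C2–C1=C10, in which C9–C10 forms as C2–C7 breaks and the C7 enolate results, protonated on work-up. The closest known reaction type is the anionic oxy-Cope rearrangement of 2-vinylbicyclo[2.2.2]oct-5-en-2-ols to cis-fused decalones. Ring B (C5–C6–C7–C8–C9–C10) closes suprafacially through the boat-like array that the bicycle enforces, formally a 6-exo closure of C9 onto C10 of the C1=C10 bond. The new stereocentre C10 is controlled by the tether, since C9 can only reach the face of C10 that carries the C6–C7 bridge, so H-10 ends up cis to the C5 methyl group, while C3, C4 and C5 are carried over unchanged. The step needs the [3,3] path to win over a [1,3] shift and over fragmentation, which is secured by the syn relationship of vinyl group and etheno bridge set in step 6 and by the alkoxide weakening the C2–C7 bond; the enolate is regiodefined as C7=C8.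

Step 8
Reactants: 13 decalone
Product: 15 (3S,4R,5S,10S)-8-hydroxy-3-(tert-butyldimethylsilyloxy)-4,5-dimethyldecal-1-en-7-one (C8 epimers), via sodium enolate 14 (not isolated)
Conditions: NaN(SiMe3)2, THF, −78 °C; 2-(phenylsulfonyl)-3-phenyloxaziridine, −78 °C; then AcOH
Reagents that add atoms: 2-(phenylsulfonyl)-3-phenyloxaziridine, O=S(=O)(c1ccccc1)N1OC1c1ccccc1
Why: Kinetic deprotonation by the bulky sodium amide should take place at C8 and not at the neopentyl C6 next to the quaternary C5, giving the sodium C7=C8 enolate, whose electrophilic hydroxylation by the N-sulfonyloxaziridine (Davis enolate α-hydroxylation, for which sodium enolates are the usual substrates) gives the acyloin; the C8 configuration is not controlled and is erased in step 9.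

Step 9
Reactants: 15 acyloin
Product: 16 (3S,4R,5S,10S)-3-(tert-butyldimethylsilyloxy)-4,5-dimethyldecal-1-ene-7,8-dione (expected to be largely enolised)
Conditions: Dess–Martin periodinane, CH2Cl2, 0 °C → rt
Reagents that add atoms: none
Why: Dess–Martin oxidation of the secondary acyloin hydroxyl gives the 1,2-diketone under near-neutral conditions that leave the silyl ether and the C1=C2 alkene untouched.

Step 10
Reactants: 16 dione
Product: 17 (3S,4R,5S)-3-(tert-butyldimethylsilyloxy)-7-hydroxy-4,5-dimethyldecalin-1,6,9-trien-8-one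
Conditions: DDQ (1.2 equiv), 1,4-dioxane, 60–80 °C
Reagents that add atoms: none
Why: DDQ dehydrogenation through the C8=C9 enol removes the doubly allylic hydride at C10 and the cation loses the enol proton to give the C9=C10 enone, after which the remaining C7 carbonyl can enolise only towards C6 (C5 is quaternary), so the cross-conjugated diosphenol of the target forms and the transient C10 centre disappears.

Step 11
Reactants: 17 diosphenol
Product: 18 (3S,4R,5S)-3-(tert-butyldimethylsilyloxy)-7-(methoxymethoxy)-4,5-dimethyldecalin-1,6,9-trien-8-one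
Conditions: MOMCl, i-Pr2NEt, CH2Cl2, 0 °C → rt
Reagents that add atoms: chloromethyl methyl ether, COCCl
Why: The acidic enol hydroxyl is O-alkylated by the hard alkoxymethyl chloride (acetal-type protection), which masks it against acylation in step 20 with a group that survives fluoride.

Step 12
Reactants: 18 methoxymethyl ether
Product: 19 (3S,4R,5S)-3-hydroxy-7-(methoxymethoxy)-4,5-dimethyldecalin-1,6,9-trien-8-one
Conditions: HF·pyridine, pyridine, THF, 0 °C → rt
Reagents that add atoms: none
Why: Fluoride-mediated desilylation under buffered, non-basic conditions frees the C3 alcohol without cleaving the acetal and without deprotonating the vinylogous C3–H of the trienone.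

Step 13
Reactants: 20 (R)-4-benzyloxazolidin-2-one; 21 butanoyl chloride
Product: 22 (R)-4-benzyl-3-butanoyloxazolidin-2-one
Conditions: Et3N, DMAP (cat.), CH2Cl2, 0 °C → rt
Reagents that add atoms: none
Why: N-Acylation of the oxazolidinone by the acid chloride under nucleophilic catalysis attaches the chiral auxiliary to the four-carbon acyl unit.

Step 14
Reactants: 22 N-butanoyl imide
Product: 24 (R)-4-benzyl-3-[(S)-2-(hydroxymethyl)butanoyl]oxazolidin-2-one, via titanium enolate 23 (not isolated)
Conditions: TiCl4, i-Pr2NEt, CH2Cl2, 0 °C; then 1,3,5-trioxane, TiCl4, 0 °C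
Reagents that add atoms: 1,3,5-trioxane, C1OCOCO1
Why: Soft enolisation gives the chelated Z titanium enolate, which is hydroxymethylated by the formaldehyde equivalent on the face opposite the benzyl group of the auxiliary (auxiliary-controlled aldol-type hydroxymethylation), setting the side-chain stereocentre as S.

Step 15
Reactants: 24 hydroxymethyl imide
Product: 25 (R)-4-benzyl-3-[(S)-2-[(tert-butyldimethylsilyloxy)methyl]butanoyl]oxazolidin-2-one
Conditions: TBSCl, imidazole, DMF, rt
Reagents that add atoms: tert-butyldimethylsilyl chloride, CC(C)(C)[Si](C)(C)Cl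
Why: Silylation of the primary alcohol under mild base protects it for the later steps and avoids retro-aldol loss of formaldehyde.

Step 16
Reactants: 25 silylated imide
Product: 26 (R)-2-[(tert-butyldimethylsilyloxy)methyl]butan-1-ol
Conditions: LiBH4, MeOH (1 equiv), THF, 0 °C
Reagents that add atoms: none
Why: Hydride reduction of the exocyclic imide carbonyl cleaves the auxiliary reductively and gives the primary alcohol without touching the stereocentre, and the low temperature should keep the silyl group from migrating between the two primary oxygens, which would erode the enantiomeric purity.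

Step 17
Reactants: 26 alcohol
Product: 27 (S)-2-[(tert-butyldimethylsilyloxy)methyl]butanal
Conditions: Dess–Martin periodinane, CH2Cl2, 0 °C → rt
Reagents that add atoms: none
Why: Dess–Martin oxidation gives the α-branched aldehyde under non-basic conditions, so the stereocentre next to the carbonyl is not epimerised; the aldehyde is used at once.

Step 18
Reactants: 27 aldehyde; 28 triethyl 4-phosphonocrotonate
Product: 30 ethyl (2E,4E,6R)-6-[(tert-butyldimethylsilyloxy)methyl]octa-2,4-dienoate, via lithiated phosphonate 29 (not isolated)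
Conditions: LiN(SiMe3)2, THF, −78 °C; then 27, −78 → 0 °C
Reagents that add atoms: none
Why: Vinylogous Horner–Wadsworth–Emmons olefination with the stabilised allylic phosphonate anion forms the C4=C5 bond with E geometry, as expected for stabilised phosphonates, while the C2=C3 geometry is carried over from the crotonate.

Step 19
Reactants: 30 dienoate ester
Product: 31 (2E,4E,6R)-6-[(tert-butyldimethylsilyloxy)methyl]octa-2,4-dienoic acid
Conditions: LiOH, THF/MeOH/H2O, rt; then 1 M HCl to pH 4
Reagents that add atoms: lithium hydroxide, [Li+].[OH-]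
Why: Saponification of the ethyl ester by acyl–oxygen cleavage gives the acid, and the primary silyl ether is stable to dilute hydroxide at room temperature.

Step 20
Reactants: 19 C3 alcohol; 31 side-chain acid
Product: 33 (4aS,5R,6S)-3-(methoxymethoxy)-4a,5-dimethyl-2-oxo-2,4a,5,6-tetrahydronaphthalen-6-yl (2E,4E,6R)-6-[(tert-butyldimethylsilyloxy)methyl]octa-2,4-dienoate, via mixed anhydride 32 (not isolated)
Conditions: 2,4,6-trichlorobenzoyl chloride, Et3N, THF, rt; then 19, DMAP, toluene, rt
Reagents that add atoms: none
Why: In this Yamaguchi esterification DMAP attacks the mixed anhydride at the less hindered dienoyl carbonyl and the acylpyridinium acylates the hindered allylic C3 alcohol with retention at C3, because the C–O bond of the alcohol is not broken.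

Step 21
Reactants: 33 protected ester
Product: 34 septeremophilane E
Conditions: TFA/H2O (9:1), CH2Cl2, 0 °C → rt
Reagents that add atoms: none
Why: Acid hydrolysis cleaves the methoxymethyl acetal of the diosphenol and the primary silyl ether in one operation, while the C3 ester should be spared because ionisation at C3 would give a cation conjugated to the electron-poor dienone.

Compound list
1 | 2-methoxy-3-methylphenol | COc1c(C)cccc1O | starting material
2 | (Z)-prop-1-enyl acetate | C/C=C\OC(C)=O | starting material
3 | 6,6-dimethoxy-5-methylcyclohexa-2,4-dien-1-one (masked o-benzoquinone) | COC1(OC)C(C)=CC=CC1=O | intermediate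
4 | racemic (1R*,4S*,7R*,8R*)-7-acetoxy-3,3-dimethoxy-4,8-dimethylbicyclo[2.2.2]oct-5-en-2-one, OAc and 8-CH3 syn to C5=C6 (SMILES shows the enantiomer carried on) | CC(=O)O[C@H]1[C@H]2C=C[C@](C)(C(OC)(OC)C2=O)[C@H]1C | intermediate
5 | racemic (1R*,4S*,7R*,8R*)-7-hydroxy-3,3-dimethoxy-4,8-dimethylbicyclo[2.2.2]oct-5-en-2-one (SMILES shows the enantiomer carried on) | O[C@H]1[C@H]2C=C[C@](C)(C(OC)(OC)C2=O)[C@H]1C | intermediate
6 | (1R,4S,7R,8R)-7-hydroxy-3,3-dimethoxy-4,8-dimethylbicyclo[2.2.2]oct-5-en-2-one | O[C@H]1[C@H]2C=C[C@](C)(C(OC)(OC)C2=O)[C@H]1C | intermediate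
7 | (1R,4S,7R,8R)-7-(tert-butyldimethylsilyloxy)-3,3-dimethoxy-4,8-dimethylbicyclo[2.2.2]oct-5-en-2-one | CC(C)(C)[Si](C)(C)O[C@H]1[C@H]2C=C[C@](C)(C(OC)(OC)C2=O)[C@H]1C | intermediate
8 | (1R,4S,7R,8R)-7-(tert-butyldimethylsilyloxy)-4,8-dimethylbicyclo[2.2.2]oct-5-en-2-one | CC(C)(C)[Si](C)(C)O[C@H]1[C@H]2C=C[C@](C)(CC2=O)[C@H]1C | intermediate
9 | vinylmagnesium bromide | C=C[Mg]Br | starting material
10 | (1R,2S,4S,7R,8R)-7-(tert-butyldimethylsilyloxy)-4,8-dimethyl-2-vinylbicyclo[2.2.2]oct-5-en-2-ol, vinyl syn to C5=C6 | CC(C)(C)[Si](C)(C)O[C@H]1[C@H]2C=C[C@](C)(C[C@]2(O)C=C)[C@H]1C | intermediate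
11 | potassium alkoxide of 10 | CC(C)(C)[Si](C)(C)O[C@H]1[C@H]2C=C[C@](C)(C[C@]2([O-])C=C)[C@H]1C.[K+] | intermediate
12 | potassium C7=C8 enolate of 13 | CC(C)(C)[Si](C)(C)O[C@H]1C=C[C@@H]2CC=C([O-])C[C@]2(C)[C@H]1C.[K+] | intermediate
13 | cis-fused (3S,4R,5S,10S)-3-(tert-butyldimethylsilyloxy)-4,5-dimethyldecal-1-en-7-one | CC(C)(C)[Si](C)(C)O[C@H]1C=C[C@@H]2CCC(=O)C[C@]2(C)[C@H]1C | intermediate
14 | sodium C7=C8 enolate of 13 | CC(C)(C)[Si](C)(C)O[C@H]1C=C[C@@H]2CC=C([O-])C[C@]2(C)[C@H]1C.[Na+] | intermediate
15 | (3S,4R,5S,10S)-8-hydroxy-3-(tert-butyldimethylsilyloxy)-4,5-dimethyldecal-1-en-7-one (C8 epimers) | CC(C)(C)[Si](C)(C)O[C@H]1C=C[C@@H]2CC(O)C(=O)C[C@]2(C)[C@H]1C | intermediate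
16 | (3S,4R,5S,10S)-3-(tert-butyldimethylsilyloxy)-4,5-dimethyldecal-1-ene-7,8-dione | CC(C)(C)[Si](C)(C)O[C@H]1C=C[C@@H]2CC(=O)C(=O)C[C@]2(C)[C@H]1C | intermediate
17 | (3S,4R,5S)-3-(tert-butyldimethylsilyloxy)-7-hydroxy-4,5-dimethyldecalin-1,6,9-trien-8-one | CC(C)(C)[Si](C)(C)O[C@H]1C=CC2=CC(=O)C(O)=C[C@]2(C)[C@H]1C | intermediate
18 | (3S,4R,5S)-3-(tert-butyldimethylsilyloxy)-7-(methoxymethoxy)-4,5-dimethyldecalin-1,6,9-trien-8-one | CC(C)(C)[Si](C)(C)O[C@H]1C=CC2=CC(=O)C(OCOC)=C[C@]2(C)[C@H]1C | intermediate
19 | (3S,4R,5S)-3-hydroxy-7-(methoxymethoxy)-4,5-dimethyldecalin-1,6,9-trien-8-one | O[C@H]1C=CC2=CC(=O)C(OCOC)=C[C@]2(C)[C@H]1C | intermediate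
20 | (R)-4-benzyloxazolidin-2-one | O=C1N[C@H](Cc2ccccc2)CO1 | starting material
21 | butanoyl chloride | CCCC(Cl)=O | starting material
22 | (R)-4-benzyl-3-butanoyloxazolidin-2-one | CCCC(=O)N1[C@H](Cc2ccccc2)COC1=O | intermediate
23 | (Z)-trichlorotitanium enolate of 22 | CC/C=C(\O[Ti](Cl)(Cl)Cl)N1[C@H](Cc2ccccc2)COC1=O | intermediate
24 | (R)-4-benzyl-3-[(S)-2-(hydroxymethyl)butanoyl]oxazolidin-2-one | CC[C@H](C(=O)N1[C@H](Cc2ccccc2)COC1=O)CO | intermediate
25 | (R)-4-benzyl-3-[(S)-2-[(tert-butyldimethylsilyloxy)methyl]butanoyl]oxazolidin-2-one | CC[C@H](C(=O)N1[C@H](Cc2ccccc2)COC1=O)CO[Si](C)(C)C(C)(C)C | intermediate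
26 | (R)-2-[(tert-butyldimethylsilyloxy)methyl]butan-1-ol | CC[C@H](CO)CO[Si](C)(C)C(C)(C)C | intermediate
27 | (S)-2-[(tert-butyldimethylsilyloxy)methyl]butanal | CC[C@H](C=O)CO[Si](C)(C)C(C)(C)C | intermediate
28 | triethyl 4-phosphonocrotonate | CCOC(=O)/C=C/CP(=O)(OCC)OCC | starting material
29 | lithium salt of the phosphonate carbanion of 28 | CCOC(=O)/C=C/[CH-]P(=O)(OCC)OCC.[Li+] | intermediate
30 | ethyl (2E,4E,6R)-6-[(tert-butyldimethylsilyloxy)methyl]octa-2,4-dienoate | CC[C@H](/C=C/C=C/C(=O)OCC)CO[Si](C)(C)C(C)(C)C | intermediate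
31 | (2E,4E,6R)-6-[(tert-butyldimethylsilyloxy)methyl]octa-2,4-dienoic acid | CC[C@H](/C=C/C=C/C(=O)O)CO[Si](C)(C)C(C)(C)C | intermediate
32 | mixed anhydride of 31 with 2,4,6-trichlorobenzoic acid | CC[C@H](/C=C/C=C/C(=O)OC(=O)c1c(Cl)cc(Cl)cc1Cl)CO[Si](C)(C)C(C)(C)C | intermediate
33 | (4aS,5R,6S)-3-(methoxymethoxy)-4a,5-dimethyl-2-oxo-2,4a,5,6-tetrahydronaphthalen-6-yl (2E,4E,6R)-6-[(tert-butyldimethylsilyloxy)methyl]octa-2,4-dienoate | CC[C@H](/C=C/C=C/C(=O)O[C@H]1C=CC2=CC(=O)C(OCOC)=C[C@]2(C)[C@H]1C)CO[Si](C)(C)C(C)(C)C | intermediate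
34 | septeremophilane E, (4aS,5R,6S)-3-hydroxy-4a,5-dimethyl-2-oxo-2,4a,5,6-tetrahydronaphthalen-6-yl (2E,4E,6R)-6-(hydroxymethyl)octa-2,4-dienoate | CC[C@H](/C=C/C=C/C(=O)O[C@H]1C=CC2=CC(=O)C(O)=C[C@]2(C)[C@H]1C)CO | target

Total step count: 21. Longest linear sequence: 14 steps (steps 1–12, 20 and 21); the side-chain acid takes 7 steps (13–19).

Steps most likely to fail

Step 1. The cycloaddition may be outrun by self-dimerisation of the dienone, because the 1,2-disubstituted enol acetate is a weak nucleophilic dienophile and has to bond to the methyl-bearing diene terminus; the higher temperature then needed may also erode the endo preference. The fallback sets out from 1 and comes back at 5. Allyl 4-methoxybenzyl ether is isomerised with KOt-Bu in DMSO to the more electron-rich (Z)-4-methoxybenzyl prop-1-enyl ether F1. Oxidation of 1 with PhI(OAc)2 in MeOH in the presence of F1 should give, by the same inverse-demand cycloaddition, the racemic endo,endo 7-(4-methoxybenzyloxy) adduct F2. Oxidative ether cleavage with DDQ in wet CH2Cl2 then gives racemic alcohol 5, so step 2 is no longer needed.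

Step 3. The lipase may discriminate poorly between the enantiomers or not turn over at all, since the hydroxyl is endo and hindered and the two arms at the carbinol carbon are of similar size. The fallback sets out from 5 and comes back at 6, and is a classical resolution through covalent diastereomers. Alcohol 5 is esterified with (S)-2-methoxy-2-phenylacetic acid (DCC, DMAP cat., CH2Cl2, 0 °C) to the (S)-O-methylmandelate ester of the wanted enantiomer F3 and the (S)-O-methylmandelate ester of the mirror-image alcohol F4. These are separated by chromatography or crystallisation and assigned by the shielding pattern of the mandelate phenyl group or by X-ray analysis. HCl-catalysed methanolysis of F3, as in step 2, then returns enantiopure 6.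

Step 10. Hydride abstraction may be slow, may occur at the wrong site (C3–H next to the silyl ether), or the product may be oxidised further. The fallback sets out from 16 and comes back at 17. The dione is converted with TMSOTf and Et3N into the 7,8-bis(trimethylsilyloxy)-6,8-diene F5, which is treated with Pd(OAc)2 in MeCN (Saegusa–Ito oxidation). Only palladation at C9 leaves a β-hydrogen (H-10) for elimination, so C9=C10 is formed whichever enol ether reacts first. Mild acidic work-up hydrolyses the remaining C7 silyl enol ether and gives 17.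

Further compounds
F1 | step 1 | (Z)-4-methoxybenzyl prop-1-enyl ether | C/C=C\OCc1ccc(OC)cc1
F2 | step 1 | racemic endo,endo 7-(4-methoxybenzyloxy)-3,3-dimethoxy-4,8-dimethylbicyclo[2.2.2]oct-5-en-2-one (SMILES shows the enantiomer carried on) | COc1ccc(cc1)CO[C@H]1[C@H]2C=C[C@](C)(C(OC)(OC)C2=O)[C@H]1C
F3 | step 3 | (1R,4S,7R,8R)-3,3-dimethoxy-4,8-dimethyl-2-oxobicyclo[2.2.2]oct-5-en-7-yl (S)-2-methoxy-2-phenylacetate | CO[C@H](C(=O)O[C@H]1[C@H]2C=C[C@](C)(C(OC)(OC)C2=O)[C@H]1C)c1ccccc1
F4 | step 3 | (1S,4R,7S,8S)-3,3-dimethoxy-4,8-dimethyl-2-oxobicyclo[2.2.2]oct-5-en-7-yl (S)-2-methoxy-2-phenylacetate | CO[C@H](C(=O)O[C@@H]1[C@@H]2C=C[C@@](C)(C(OC)(OC)C2=O)[C@@H]1C)c1ccccc1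
F5 | step 10 | (3S,4R,5S,10R)-3-(tert-butyldimethylsilyloxy)-4,5-dimethyl-7,8-bis(trimethylsilyloxy)decalin-1,6,8-triene | CC(C)(C)[Si](C)(C)O[C@H]1C=C[C@@H]2C=C(O[Si](C)(C)C)C(O[Si](C)(C)C)=C[C@]2(C)[C@H]1C
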